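**Retrosynthetic overview**
1. Target ⇒ cut the bond between ring-A C3′ and the methine carbon. It is formed last by an enantioselective Friedel–Crafts alkylation of the chalcone helichrysetin with an achiral dienyl para-quinone methide, which a chiral phosphoric acid generates from the racemic diarylheptenol. This step sets the only stereocentre.
2. Helichrysetin ⇒ Claisen–Schmidt condensation of 2′,4′-dihydroxy-6′-methoxyacetophenone with 4-hydroxybenzaldehyde.
3. Racemic (E)-1,7-bis(4-hydroxyphenyl)hept-1-en-3-ol ⇒ Luche reduction of the enone ⇒ aldol condensation of 6-(4-hydroxyphenyl)hexan-2-one with 4-hydroxybenzaldehyde.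
4. The methyl ketone ⇒ Sonogashira coupling of 4-iodophenol with hex-5-yn-2-one, then hydrogenation.
5. Rings: none is formed. All three benzene rings are bought and no protecting group is used.

Assumption: 4-iodophenol, hex-5-yn-2-one, 4-hydroxybenzaldehyde and 2′,4′-dihydroxy-6′-methoxyacetophenone are catalogue compounds; the racemic allylic alcohol made on the way is acceptable because its carbinol centre is erased before the stereocentre is set.

**Route**

Step 1
Reactants: 1 4-iodophenol; 2 hex-5-yn-2-one
Product: 3 6-(4-hydroxyphenyl)hex-5-yn-2-one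
Conditions: PdCl2(PPh3)2 (2 mol%), CuI (4 mol%), Et3N, THF, rt, 12 h
Reagents that add atoms: none
Why: Sonogashira coupling of an aryl iodide with a terminal alkyne is regiospecific, runs at room temperature and tolerates the free phenol and the remote ketone.

Step 2
Reactants: 3 6-(4-hydroxyphenyl)hex-5-yn-2-one
Product: 4 6-(4-hydroxyphenyl)hexan-2-one
Conditions: H2 (1 atm), 10% Pd/C, EtOAc, rt
Reagents that add atoms: none
Why: Heterogeneous catalytic hydrogenation takes the alkyne to the alkane while the dialkyl ketone and the phenol are inert under 1 atm H2.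

Step 3
Reactants: 4 6-(4-hydroxyphenyl)hexan-2-one; 5 4-hydroxybenzaldehyde
Product: 6 (E)-1,7-bis(4-hydroxyphenyl)hept-1-en-3-one
Conditions: pyrrolidine (30 mol%), AcOH (30 mol%), THF, 45 °C, 24 h
Reagents that add atoms: none
Why: Amine/acid-catalysed Claisen–Schmidt (aldol) condensation reacts at the methyl side of the ketone, forms no deactivating phenoxide from the aldehyde and gives the conjugated (E)-enone as the thermodynamic product.

Step 4
Reactants: 6 (E)-1,7-bis(4-hydroxyphenyl)hept-1-en-3-one
Product: 7 racemic (E)-1,7-bis(4-hydroxyphenyl)hept-1-en-3-ol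
Conditions: NaBH4, CeCl3·7H2O, MeOH, −20 °C; sat. NH4Cl; chromatography on Et3N-washed SiO2
Reagents that add atoms: none
Why: Luche reduction gives clean 1,2-reduction of the enone, and the racemic carbinol centre does not matter because it is destroyed in step 6.

Step 5
Reactants: 8 2′,4′-dihydroxy-6′-methoxyacetophenone; 5 4-hydroxybenzaldehyde
Product: 9 helichrysetin [(E)-1-(2,4-dihydroxy-6-methoxyphenyl)-3-(4-hydroxyphenyl)prop-2-en-1-one]
Conditions: KOH (50% aq, 15 equiv), EtOH, rt to 40 °C, 48 h; then cold 1 M HCl to pH 4
Reagents that add atoms: none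
Why: Claisen–Schmidt condensation at the only enolisable position gives the (E)-chalcone, which stays ring-open in strong alkali and is kept from flavanone closure by cold acidification.

Step 6
Reactants: 7 racemic (E)-1,7-bis(4-hydroxyphenyl)hept-1-en-3-ol; 9 helichrysetin (1.5 equiv)
Product: 11 target, via dienyl para-quinone methide 10 (not isolated)
Conditions: TRIP [3,3′-bis(2,4,6-triisopropylphenyl)-BINOL hydrogen phosphate] (10 mol%, enantiomer giving 11), 5 Å MS, CH2Cl2/EtOAc 5:1, 0 °C, 7 added over 6 h, then 36 h
Reagents that add atoms: none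
Why: Proposed new method: a chiral-phosphoric-acid-catalysed, stereoconvergent dehydrative Friedel–Crafts alkylation in which the acid ionises racemic 7 to the achiral s-trans dienyl para-quinone methide 10 (erasing the carbinol centre) and then, hydrogen-bonded through P–OH to the carbonyl oxygen of 10 and through P=O to the free 4′-OH of 9, delivers C3′ of 9 to one face of the δ-carbon (1,8-addition), which re-aromatises the phenol, leaves the (E)-styrene and sets the (R)-methine; δ- over α-attack is expected because only it keeps the styrene conjugation, and C3′ over C5′ because the 6′-OMe methyl is turned towards C5′ by the neighbouring acyl group while the chelated 2′-OH leaves C3′ open; the closest known reaction types are CPA-catalysed 1,6-additions of phenols and naphthols to para-quinone methides made in situ from p-hydroxybenzyl alcohols and CPA-catalysed 1,8-additions to alkynyl para-quinone methides from propargylic alcohols, neither shown for a δ-alkyl dienyl para-quinone methide or for an unprotected acylphloroglucinol chalcone.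

**Compound list**
1 | 4-iodophenol | Oc1ccc(I)cc1 | starting material
2 | hex-5-yn-2-one | CC(=O)CCC#C | starting material
3 | 6-(4-hydroxyphenyl)hex-5-yn-2-one | CC(=O)CCC#Cc1ccc(O)cc1 | intermediate
4 | 6-(4-hydroxyphenyl)hexan-2-one | CC(=O)CCCCc1ccc(O)cc1 | intermediate
5 | 4-hydroxybenzaldehyde | O=Cc1ccc(O)cc1 | starting material
6 | (E)-1,7-bis(4-hydroxyphenyl)hept-1-en-3-one | O=C(/C=C/c1ccc(O)cc1)CCCCc1ccc(O)cc1 | intermediate
7 | racemic (E)-1,7-bis(4-hydroxyphenyl)hept-1-en-3-ol | OC(/C=C/c1ccc(O)cc1)CCCCc1ccc(O)cc1 | intermediate
8 | 2′,4′-dihydroxy-6′-methoxyacetophenone [1-(2,4-dihydroxy-6-methoxyphenyl)ethan-1-one] | COc1cc(O)cc(O)c1C(C)=O | starting material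
9 | helichrysetin [(E)-1-(2,4-dihydroxy-6-methoxyphenyl)-3-(4-hydroxyphenyl)prop-2-en-1-one] | COc1cc(O)cc(O)c1C(=O)/C=C/c1ccc(O)cc1 | intermediate
10 | 4-[(2E)-7-(4-hydroxyphenyl)hept-2-en-1-ylidene]cyclohexa-2,5-dien-1-one (dienyl para-quinone methide) | O=C1C=CC(=C/C=C/CCCCc2ccc(O)cc2)C=C1 | intermediate (not isolated)
11 | (E)-1-{2,4-dihydroxy-3-[(1E,3R)-1,7-bis(4-hydroxyphenyl)hept-1-en-3-yl]-6-methoxyphenyl}-3-(4-hydroxyphenyl)prop-2-en-1-one | COc1cc(O)c([C@@H](/C=C/c2ccc(O)cc2)CCCCc2ccc(O)cc2)c(O)c1C(=O)/C=C/c1ccc(O)cc1 | target

**Totals**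
Total steps: 6. Longest linear sequence: 5 (steps 1, 2, 3, 4, 6); step 5 is a one-step side branch.

**Three steps most likely to fail**

Step 6 (the proposed new method) is the main risk.
- The enantioselectivity at a carbon eight atoms from the anchoring oxygen is untested, and the free OH groups of 7 and 9 compete for the catalyst.
- The absolute sense of induction with TRIP is not established. It must be checked by chiral HPLC and by comparing rotation with natural material.
- The C3′/C5′ and δ/α selectivities are expected but not proven.
- The acid can close the product to a flavan-type chroman through the p-hydroxystyrene, so the reaction is kept at 0 °C and stopped at full conversion of 7.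
- 10 can oligomerise, hence slow addition of 7 and excess 9.

The fallback sets out from 7 and 9 and comes back at 11. The same bond is made without asymmetric induction by the known Brønsted-acid Friedel–Crafts alkylation of a phloroglucinol ring with a p-hydroxycinnamyl-type alcohol (diphenyl phosphate 10 mol%, CH2Cl2/EtOAc, 0 °C). This gives the racemic target F1, with any C5′ isomer removed on silica. Preparative HPLC on a chiral stationary phase (amylose tris(3,5-dimethylphenylcarbamate), hexane/i-PrOH) then resolves it into 11 and its mirror image, the (S)-enantiomer F2, which is set aside.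

Step 5 is the second risk. The unprotected Claisen–Schmidt condensation runs through a poorly reactive polyanion with a phenoxide-deactivated aldehyde, so conversion may be low.

The fallback sets out from 8 and 5 and comes back at 9, using the usual protecting-group route to such chalcones:
- MOMCl/i-Pr2NEt (CH2Cl2, 0 °C) converts 8, at the non-chelated 4′-OH only, into 1-[2-hydroxy-6-methoxy-4-(methoxymethoxy)phenyl]ethan-1-one F3.
- The same reagents convert 5 into 4-(methoxymethoxy)benzaldehyde F4.
- KOH/EtOH condensation of F3 with F4 gives (E)-1-[2-hydroxy-6-methoxy-4-(methoxymethoxy)phenyl]-3-[4-(methoxymethoxy)phenyl]prop-2-en-1-one F5.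
- HCl/MeOH at 40 °C removes both MOM groups to give 9.

Step 3 is the third risk. The free hydroxybenzaldehyde may condense sluggishly, and some reaction at the methylene side or double condensation is possible.

The fallback sets out from 4 and comes back at 6. Ketone 4 is condensed under classical hydroxide conditions (NaOH, EtOH/H2O, rt) with the non-deactivated 4-(methoxymethoxy)benzaldehyde F4, made from 5 as in the fallback to step 5. This gives (E)-7-(4-hydroxyphenyl)-1-[4-(methoxymethoxy)phenyl]hept-1-en-3-one F6, with base directing the reaction to the methyl group. HCl/MeOH at 40 °C then frees the phenol to give 6.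

**Further compounds**
F1 | step 6 | racemic target | COc1cc(O)c(C(/C=C/c2ccc(O)cc2)CCCCc2ccc(O)cc2)c(O)c1C(=O)/C=C/c1ccc(O)cc1
F2 | step 6 | (S)-enantiomer of 11 | COc1cc(O)c([C@H](/C=C/c2ccc(O)cc2)CCCCc2ccc(O)cc2)c(O)c1C(=O)/C=C/c1ccc(O)cc1
F3 | step 5 | 1-[2-hydroxy-6-methoxy-4-(methoxymethoxy)phenyl]ethan-1-one | COCOc1cc(O)c(C(C)=O)c(OC)c1
F4 | step 5 | 4-(methoxymethoxy)benzaldehyde | COCOc1ccc(C=O)cc1
F5 | step 5 | (E)-1-[2-hydroxy-6-methoxy-4-(methoxymethoxy)phenyl]-3-[4-(methoxymethoxy)phenyl]prop-2-en-1-one | COCOc1ccc(/C=C/C(=O)c2c(O)cc(OCOC)cc2OC)cc1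
F6 | step 3 | (E)-7-(4-hydroxyphenyl)-1-[4-(methoxymethoxy)phenyl]hept-1-en-3-one | COCOc1ccc(/C=C/C(=O)CCCCc2ccc(O)cc2)cc1
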